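# Total synthesis proposal for CNP0119857.1, the (3R)-isoflavan 23

## Analysis of the target

Target 23 is a (3R)-isoflavan. Aromatic ring A is fused to the dihydropyran ring C (O1, C2, C3, C4). Ring B sits on C3 and is fused through O2' and C3' to a 2,2-dimethyl-2H-pyran, ring D. Ring A is pentasubstituted (C4 on C4a, OMe on C5, prenyl on C6, OH on C7, O1 on C8a), and ring B keeps a free 4'-OH next to the chromene carbon C3'.

C3 is the only stereocentre. It is a tertiary benzylic CH between two methylene groups, so nothing in the molecule can relay selectivity to it and it must be set absolutely. The prenyl and chromene alkenes forbid catalytic hydrogenation, the 6-prenyl/7-OH pair and the chromene suffer in strong acid, and both oxygenated rings are easily oxidised.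

The hard points are therefore:
- the isolated stereocentre;
- telling apart five ring oxygens spread over a phloroglucinol and a resorcinol nucleus;
- closing ring D on O2'/C3' and not on O4'.

The plan rests on the chain O2'–C2'–C1'–C3–C4. A temporary bond between O2' and C4 turns these five atoms into a dihydrobenzofuran, so C4 can be held as the CH2 of a 2'-O-benzyl ether while C3–C4 is made beside it. C4 is benzylic to ring A, which has oxygen at both ortho positions and at the para position. The temporary bond can therefore be cut again by hydride, and the cut frees exactly the 2'-OH on which ring D is built.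

## Retrosynthetic reasoning

**Phenols and ring D (23 ⇒ 22 ⇒ 19 ⇒ 17 + 18).**
- The two phenols of 23 are masked as silyl ethers in 22, so the last step is a mild desilylation that touches neither alkene.
- Ring D is cut at C3'–CH= (back to the aryl propargyl ether 19) and then at O2'–CMe2 (back to phenol 17 and the tertiary propargylic chloride 18).
- The cut is made here because O2' has one free ortho carbon only, C3'. C1' is blocked by C3, so the sigmatropic shift has a single outlet.
- An activated halide is needed because a tertiary propargylic alcohol cannot be joined to a phenol by redox condensation.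
- The forward sequence requires 2'-OH to be the only free hydroxyl of 17.

**Reconnection of O2' to C4 (17 ⇒ 16).**
- A bond is added here, not cut: joining O2' to C4 turns isoflavan 17 into the cis-pterocarpan 16.
- This gives C3 a neighbouring functionalised carbon and places it in a five-membered ring that can be made stereoselectively.
- It also keeps O2' masked from the other phenols without a protecting group.
- The forward reaction must cleave C4–O2' only. That bond ionises easily because of ring A, whereas C2–O1 is an ordinary alkyl aryl ether.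
- Hydride must reach C4 faster than H3 is lost.

**O1–C2 (16 ⇒ 15 ⇒ 14).**
- Ring C is cut at the alkyl–oxygen bond, leading through phenol 15 to the diol-type precursor 14 (primary alcohol plus two ring-A phenols).
- Cutting here and not at O1–C8a lets ring A keep its third phloroglucinol oxygen from the start.
- The closure must precede the untethering. While O2' is still tied to C4, only the C8a oxygen can reach C2.
- The ring closure itself tells O1 from O7, so these two oxygens need not be differentiated earlier. O7 is silylated afterwards (15 to 16).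

**Oxidation level at C2 and the allyl groups (14 ⇒ 13 ⇒ 12).**
- The phenols of 14 come from the bis-allyl ether 13, and its CH2OH comes from the ester of 12.
- The ester carbon is C2 of the isoflavan, so no carbon is wasted.
- The reduction must be non-basic, because C3–H of 12 is both benzylic and alpha to the ester.

**C3–C4 (12 ⇒ 11), the key disconnection.**
- Cutting C3–C4 opens the dihydrobenzofuran to the aryldiazoacetate 11. C3 is the diazo carbon and C4 is the OCH2 of the benzyl ether tether.
- No other bond to C3 offers this: C3–C1' and C3–C2 would need intermolecular asymmetric couplings on hindered partners.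
- Here the reacting C–H bond is held five atoms away and is activated twice.
- One ring, one skeletal bond and both stereocentres of 12 arise together under the control of a chiral dirhodium carboxylate.

**Diazo group and tether (11 ⇒ 10 ⇒ 6 + 9).**
- The diazo group comes from the arylacetate 10 by diazo transfer.
- The tether bond O2'–CH2 is cut to give benzylic alcohol 6 and phenol 9.
- A redox condensation is chosen because halides of so electron-rich a benzylic system would not survive isolation.

**Ring A (6 ⇒ 5 ⇒ 4 ⇒ 3 ⇒ 1 + 2).**
- Alcohol 6 comes from aldehyde 5.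
- The methyl group of 5 is removed to give 4, whose free 2-OH is the hindered, chelated one.
- The two allyl groups are removed to give 3, and C3–prenyl is cut to give 1 and 2.
- C3 and C5 of 1 are equivalent, so the carbon alkylation has no regiochemical issue.
- After it, chelation and crowding single out the oxygen that must carry the methyl group.
- A thermal Claisen route to the prenyl group is avoided so that no allyl ether is ever heated.

**Ring B (9 ⇒ 8 ⇒ 7).**
- The silyl group is taken off the less hindered 4-oxygen to give 8, and the methyl ester is traced to acid 7.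

## Alternatives that were turned down

**Alternative 1:** Ring C is cut at two bonds at once, C4–C4a and O1–C2. This leads back to phloroglucinol A1 and the 2-arylacrolein A2, which already carries ring D.
- *Forward key step.* A chiral primary amine salt converts A2 into its iminium ion and A1 adds through a ring carbon to the CH2 terminus. The resulting enamine is protonated on one face at C3, and a flanking phenol closes the lactol A3.
- *In its favour.* Two bonds, ring C and the stereocentre arise in one metal-free operation. The symmetry of A1 removes any regiochemical question in the C–C bond formation, and the core is reached in far fewer steps. On convergence and step count to the core it is the stronger plan.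
- *Against it, at the stereocentre.* C3 is made by delivery of a proton, the smallest reagent, to an α-aryl enamine. In A3 it sits next to a masked aldehyde, so ring–chain tautomerism beside the amine catalyst opens a way back to the enamine and to racemisation.
- *Against it, at ring A.* Ring A arrives bare. O5 must then be methylated in preference to O7, and the prenyl group placed on C6 in preference to C8. The chroman has no carbonyl group for chelation, and both carbons lie between two oxygens.
- *Against it, at C2.* C2 must still be deoxygenated with Lewis acid and silane while the acid-sensitive chromene is present.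
- *Comparison.* The chosen strategy is longer. In exchange, all five substituents of ring A are fixed on aldehyde 5, where symmetry and chelation decide each position, and C3 stops being enolisable at alcohol 13.

**Alternative 2:** Only ring D is disconnected, at O2'–CMe2. This leads back to the 6,3'-diprenyl isoflavan A4 with a free 2'-OH and acetates on O7 and O4'.
- *Forward key step.* A high-potential quinone oxidant removes hydride from the benzylic CH2 of the 3'-prenyl group. The ortho-quinone methide formed with O2' closes by oxa-6π electrocyclisation to the diacetate A5. The C6 prenyl group lies between a methyl ether and an acetate, has no free ortho phenol, and should be spared.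
- *In its favour.* It follows the likely biogenesis and makes ring D in one step near room temperature, against two steps and strong heating here. On that point it is stronger.
- *Against it, in scope.* It is an end-game only; the isoflavan core and C3 must come from some other method. A4 also needs three phenols told apart and a second prenyl group placed on C3' between two oxygens.
- *Against it, at the oxidation.* The oxidant also meets C4–H2, activated by ring A, and C3–H. Dehydrogenation of ring C, which would erase the stereocentre, competes with the wanted oxidation.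
- *Comparison.* The chosen strategy gives the same regiochemical certainty for ring D without any oxidant, because 17 is released with 2'-OH as its only free hydroxyl. It solves C3 in the same design.

**Alternative 3:** Ring C is cut at the aryl–oxygen bond O1–C8a after an extra hydroxymethyl group has been added to C3. This gives the prochiral diol A6 with bromine on C8a.
- *Forward key step.* A monovalent copper salt with a chiral diamine couples one of the two enantiotopic CH2OH groups with the aryl bromide. Ring C closes to give A7, in which C3 is quaternary.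
- *In its favour.* Desymmetrising O-arylation of 2,2-disubstituted propane-1,3-diols is an established route to chromans and the metal is cheap. A quaternary centre cannot epimerise, so on configurational stability it is stronger than ester 12.
- *Against it, at C3.* C3 of the target carries hydrogen. The spare CH2OH must be removed with retention by oxidation and decarbonylation at a crowded centre, which costs at least two more steps with heat and much rhodium beside two alkenes.
- *Against it, at ring A.* Ring A needs bromine where the phloroglucinol oxygen stands, so aldehyde 1 no longer serves. The quaternary carbon must be built by alkylation with an unstable ring-A benzylic halide. The electron-rich, ortho-substituted bromide is also a slow partner for C–O coupling.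
- *Comparison.* The chosen strategy makes the tertiary centre directly and wastes no carbon, since the ester carbon becomes C2. It answers the lability of 12 by immediate non-basic reduction.

Key step: step 9

Assumption: Rh2(S-PTTL)4, dirhodium tetrakis[N-phthaloyl-(S)-tert-leucinate], is taken to give the (2R,3S) ester 12. If the first run shows the opposite sense, the mirror-image catalyst Rh2(R-PTTL)4 is used and nothing else changes.

## Route

Step 1
Reactants: 1 2,4,6-trihydroxybenzaldehyde; 2 1-bromo-3-methylbut-2-ene (prenyl bromide)
Product: 3 2,4,6-trihydroxy-3-(3-methylbut-2-enyl)benzaldehyde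
Conditions: KOH (1.0 equiv), H2O, argon, 0 °C to rt, 2 (0.9 equiv) added slowly
Reagents that add atoms: none
Why: C-alkylation of an ambident phloroglucinol anion: in water the phenoxide oxygens are solvated, so the soft allylic bromide is taken at carbon. C3 and C5 are equivalent, so there is no regiochemical issue, and the slight deficit of 2 limits a second prenylation.

Step 2
Reactants: 3 2,4,6-trihydroxy-3-(3-methylbut-2-enyl)benzaldehyde
Product: 4 4,6-bis(allyloxy)-2-hydroxy-3-(3-methylbut-2-enyl)benzaldehyde
Conditions: allyl bromide (2.2 equiv), K2CO3 (2.5 equiv), DMF, rt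
Reagents that add atoms: allyl bromide C=CCBr
Why: Williamson etherification in a dipolar aprotic solvent, which favours O-alkylation. The 2-OH is hydrogen-bonded to the formyl oxygen and squeezed between CHO and prenyl, so it should stay free while O4 and O6 react.

Step 3
Reactants: 4 4,6-bis(allyloxy)-2-hydroxy-3-(3-methylbut-2-enyl)benzaldehyde
Product: 5 4,6-bis(allyloxy)-2-methoxy-3-(3-methylbut-2-enyl)benzaldehyde
Conditions: MeI (3 equiv), K2CO3 (2 equiv), DMF, 40 °C
Reagents that add atoms: iodomethane CI
Why: Williamson methylation of the one remaining phenol; excess of the small electrophile and gentle warming overcome chelation and crowding. No base-labile group is present.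

Step 4
Reactants: 5 4,6-bis(allyloxy)-2-methoxy-3-(3-methylbut-2-enyl)benzaldehyde
Product: 6 [4,6-bis(allyloxy)-2-methoxy-3-(3-methylbut-2-enyl)phenyl]methanol
Conditions: NaBH4, THF–MeOH, 0 °C; aq NaHCO3 work-up
Reagents that add atoms: none
Why: Borohydride reduction of an aldehyde; ethers and alkenes are inert. The work-up stays free of acid because the trioxygenated benzylic alcohol ionises easily, and 6 is used promptly.

Step 5
Reactants: 7 2,4-dihydroxyphenylacetic acid
Product: 8 methyl 2-(2,4-dihydroxyphenyl)acetate
Conditions: MeOH, H2SO4 (cat.), reflux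
Reagents that add atoms: methanol CO
Why: Fischer esterification; in excess methanol the equilibrium with the benzofuranone lactone lies on the side of the open methyl ester.

Step 6
Reactants: 8 methyl 2-(2,4-dihydroxyphenyl)acetate
Product: 9 methyl 2-[2-hydroxy-4-(triisopropylsilyloxy)phenyl]acetate
Conditions: TIPSCl (1.05 equiv), imidazole (2 equiv), CH2Cl2, −10 to 0 °C
Reagents that add atoms: chlorotriisopropylsilane CC(C)[Si](Cl)(C(C)C)C(C)C
Why: Sterically governed mono-silylation: the bulky chlorosilane should take the 4-OH, which lies between two ring hydrogens. The 2-OH is flanked by the CH2CO2Me arm and hydrogen-bonded to its carbonyl group.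

Step 7
Reactants: 6 [4,6-bis(allyloxy)-2-methoxy-3-(3-methylbut-2-enyl)phenyl]methanol; 9 methyl 2-[2-hydroxy-4-(triisopropylsilyloxy)phenyl]acetate
Product: 10 methyl 2-[2-{[4,6-bis(allyloxy)-2-methoxy-3-(3-methylbut-2-enyl)phenyl]methoxy}-4-(triisopropylsilyloxy)phenyl]acetate
Conditions: PPh3, DIAD, toluene, 0 °C to rt; chromatography on Et3N-washed silica
Reagents that add atoms: none
Why: Mitsunobu etherification of a primary benzylic alcohol with a phenol under neutral conditions, which avoids an unstable benzylic halide and base-induced lactonisation of 9. The non-polar solvent keeps the oxyphosphonium–phenoxide pair tight and so favours O-attack.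

Step 8
Reactants: 10 methyl 2-[2-{[4,6-bis(allyloxy)-2-methoxy-3-(3-methylbut-2-enyl)phenyl]methoxy}-4-(triisopropylsilyloxy)phenyl]acetate
Product: 11 methyl 2-diazo-2-[2-{[4,6-bis(allyloxy)-2-methoxy-3-(3-methylbut-2-enyl)phenyl]methoxy}-4-(triisopropylsilyloxy)phenyl]acetate
Conditions: p-ABSA (1.3 equiv), DBU (1.5 equiv), MeCN, 0 °C to rt
Reagents that add atoms: 4-acetamidobenzenesulfonyl azide (p-ABSA) CC(=O)Nc1ccc(cc1)S(=O)(=O)N=[N+]=[N-]
Why: Regitz diazo transfer to an arylacetate, the standard entry to aryldiazoacetates. The hindered aryl silyl ether and the allyl ethers should tolerate anhydrous DBU at this temperature.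

Step 9
Reactants: 11 methyl 2-diazo-2-[2-{[4,6-bis(allyloxy)-2-methoxy-3-(3-methylbut-2-enyl)phenyl]methoxy}-4-(triisopropylsilyloxy)phenyl]acetate
Product: 12 methyl (2R,3S)-2-[4,6-bis(allyloxy)-2-methoxy-3-(3-methylbut-2-enyl)phenyl]-6-(triisopropylsilyloxy)-2,3-dihydrobenzofuran-3-carboxylate (cis)
Conditions: Rh2(S-PTTL)4 (1–2 mol %), 4 Å MS, toluene, −60 °C, slow addition of 11 (final ca. 0.01 M); neutral work-up, Et3N-washed silica
Reagents that add atoms: none
Why: The diazo carbon of 11 binds an axial site of the divalent rhodium dimer and loses N2, leaving an electrophilic donor/acceptor carbenoid at C3 (donor: ring B; acceptor: the ester whose carbon becomes C2). This carbenoid inserts into one of the two enantiotopic C–H bonds of the O2'–CH2 tether through a concerted but asynchronous three-centre transition state with hydride-transfer character, the developing positive charge at C4 being carried by O2' and by the two ortho oxygens and the para oxygen of ring A. The closest known reaction type is the enantioselective intramolecular 1,5 C–H insertion of 2-(benzyloxy)phenyl diazoacetates with chiral dirhodium carboxylates, which delivers cis-2-aryl-2,3-dihydrobenzofuran-3-carboxylates. The one ring formed, the five-membered ring O2'–C2'–C1'–C3–C4, closes by this 1,5 insertion, that is by making C3–C4. C3 is controlled by the catalyst: the four N-phthaloyl-tert-leucinate ligands wall off one face of the carbenoid, so the C–H bond can approach from one side only. C4 is fixed in the same transition state relative to C3, with ring A pointing away from the ligand wall and ending cis to the ester as the kinetic product; this centre is erased in step 14 and matters only for the ring closure of step 12. The step needs insertion to beat cyclopropanation, ylide formation and carbene dimerisation: the tether holds the activated C–H bond in a five-membered transition state, each alkene or ether oxygen of ring A could be reached only through a ring of nine or more atoms, the trisubstituted prenyl alkene is a poor partner for a hindered donor/acceptor carbenoid, and slow addition at high dilution suppresses bimolecular capture by the allyl groups. Low temperature and the non-polar solvent keep the event concerted, and work-up and chromatography stay neutral because C3–H of the cis ester is acidic.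

Step 10
Reactants: 12 methyl (2R,3S)-2-[4,6-bis(allyloxy)-2-methoxy-3-(3-methylbut-2-enyl)phenyl]-6-(triisopropylsilyloxy)-2,3-dihydrobenzofuran-3-carboxylate
Product: 13 {(2R,3R)-2-[4,6-bis(allyloxy)-2-methoxy-3-(3-methylbut-2-enyl)phenyl]-6-(triisopropylsilyloxy)-2,3-dihydrobenzofuran-3-yl}methanol
Conditions: i-Bu2AlH (3 equiv), CH2Cl2, −78 to −20 °C; aq potassium sodium tartrate
Reagents that add atoms: none
Why: Aluminium hydride reduction of an ester to the primary alcohol under non-basic conditions; excess hydride consumes the transient aldehyde at once, so C3 should not epimerise. The descriptor at C3 changes from S to R only because the priorities change, and from here on C3 is no longer enolisable.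

Step 11
Reactants: 13 {(2R,3R)-2-[4,6-bis(allyloxy)-2-methoxy-3-(3-methylbut-2-enyl)phenyl]-6-(triisopropylsilyloxy)-2,3-dihydrobenzofuran-3-yl}methanol
Product: 14 4-[(2R,3R)-3-(hydroxymethyl)-6-(triisopropylsilyloxy)-2,3-dihydrobenzofuran-2-yl]-5-methoxy-6-(3-methylbut-2-enyl)benzene-1,3-diol
Conditions: Pd(PPh3)4 (5 mol %), morpholine (6 equiv), THF, rt
Reagents that add atoms: none
Why: Tsuji–Trost-type deallylation: zerovalent palladium ionises the aryl allyl ethers and morpholine traps the π-allyl fragments. The C-bound prenyl group has no leaving group, and the silyl ether, the alcohol and both stereocentres are not addressed.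

Step 12
Reactants: 14 4-[(2R,3R)-3-(hydroxymethyl)-6-(triisopropylsilyloxy)-2,3-dihydrobenzofuran-2-yl]-5-methoxy-6-(3-methylbut-2-enyl)benzene-1,3-diol
Product: 15 (6aR,11aR)-1-methoxy-2-(3-methylbut-2-enyl)-9-(triisopropylsilyloxy)-6a,11a-dihydro-6H-benzofuro[3,2-c]chromen-3-ol (cis-pterocarpan)
Conditions: PPh3, DIAD, THF (0.01 M), 0 °C to rt
Reagents that add atoms: none
Why: Intramolecular Mitsunobu etherification (6-exo-tet) closes ring C by forming O1–C2. The cis arrangement puts CH2OH and ring A on the same face, only the ortho phenol can reach the activated carbon, and dilution holds back intermolecular attack by the other phenol. Displacement occurs at a CH2 group, so no stereocentre is touched.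

Step 13
Reactants: 15 (6aR,11aR)-1-methoxy-2-(3-methylbut-2-enyl)-9-(triisopropylsilyloxy)-6a,11a-dihydro-6H-benzofuro[3,2-c]chromen-3-ol
Product: 16 (6aR,11aR)-1-methoxy-2-(3-methylbut-2-enyl)-3,9-bis(triisopropylsilyloxy)-6a,11a-dihydro-6H-benzofuro[3,2-c]chromen (cis-pterocarpan)
Conditions: TIPSCl (1.5 equiv), imidazole (3 equiv), DMAP (cat.), DMF, rt
Reagents that add atoms: chlorotriisopropylsilane CC(C)[Si](Cl)(C(C)C)C(C)C
Why: Silylation of the single free phenol (O7 of the isoflavan) under mildly basic conditions that do not ionise the benzylic C–O bond. It ensures that the next step releases 2'-OH as the only free hydroxyl.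

Step 14
Reactants: 16 (6aR,11aR)-1-methoxy-2-(3-methylbut-2-enyl)-3,9-bis(triisopropylsilyloxy)-6a,11a-dihydro-6H-benzofuro[3,2-c]chromen
Product: 17 2-[(3R)-5-methoxy-6-(3-methylbut-2-enyl)-7-(triisopropylsilyloxy)chroman-3-yl]-5-(triisopropylsilyloxy)phenol
Conditions: Et3SiH (10 equiv), BF3·OEt2 (1.5 equiv), CH2Cl2, −78 to −40 °C; aq NaHCO3
Reagents that add atoms: none
Why: Ionic hydrogenation of an activated benzylic aryl ether: the Lewis acid ionises C4–O2' alone, because the cation is stabilised by two ortho oxygens and one para oxygen of ring A whereas C2–O1 is not benzylic. The large excess of silane should trap the cation before H3 can be lost, so C3 keeps its configuration. The anhydrous Lewis acid at low temperature spares the prenyl alkene, which has no free phenol beside it.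

Step 15
Reactants: 17 2-[(3R)-5-methoxy-6-(3-methylbut-2-enyl)-7-(triisopropylsilyloxy)chroman-3-yl]-5-(triisopropylsilyloxy)phenol; 18 3-chloro-3-methylbut-1-yne
Product: 19 (3R)-5-methoxy-6-(3-methylbut-2-enyl)-3-[2-(2-methylbut-3-yn-2-yloxy)-4-(triisopropylsilyloxy)phenyl]-7-(triisopropylsilyloxy)chroman
Conditions: 18 (1.5 equiv), CuCl2·2H2O (1 mol %), DBU (1.5 equiv), MeCN–THF, 0 °C
Reagents that add atoms: none
Why: Copper-catalysed propargylic etherification: base and copper salt convert 18 into a copper acetylide that ionises to an allenylidene-type electrophile, which the phenoxide takes at the tertiary carbon. The 2'-OH is the only free hydroxyl, so the site is unambiguous.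

Step 16
Reactants: 19 (3R)-5-methoxy-6-(3-methylbut-2-enyl)-3-[2-(2-methylbut-3-yn-2-yloxy)-4-(triisopropylsilyloxy)phenyl]-7-(triisopropylsilyloxy)chroman
Product: 22 (3R)-3-[2,2-dimethyl-5-(triisopropylsilyloxy)-2H-chromen-8-yl]-5-methoxy-6-(3-methylbut-2-enyl)-7-(triisopropylsilyloxy)chroman, via ortho-allenylphenol 20 (not isolated), via ortho-quinone methide 21 (not isolated)
Conditions: o-xylene (degassed), 140 °C
Reagents that add atoms: none
Why: Aromatic propargyl Claisen cascade: a [3,3] shift goes to C3', the only free ortho carbon of O2', and is followed by enolisation to 20, a 1,5-hydrogen shift to 21 and oxa-6π electrocyclisation to ring D. The prenyl group lies between a methyl ether and a silyl ether and has no thermal outlet, and C3 is not involved.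

Step 17
Reactants: 22 (3R)-3-[2,2-dimethyl-5-(triisopropylsilyloxy)-2H-chromen-8-yl]-5-methoxy-6-(3-methylbut-2-enyl)-7-(triisopropylsilyloxy)chroman
Product: 23 8-[(3R)-7-hydroxy-5-methoxy-6-(3-methylbut-2-enyl)chroman-3-yl]-2,2-dimethyl-2H-chromen-5-ol (CNP0119857.1)
Conditions: TBAF (2.5 equiv), AcOH (2.5 equiv), THF, 0 °C
Reagents that add atoms: none
Why: Fluoride desilylation of both aryl silyl ethers. The acetic acid buffer keeps the phenoxides protonated, which protects the electron-rich product from air oxidation, and neither alkene nor C3 is affected.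

## Compound list

1 | 2,4,6-trihydroxybenzaldehyde | O=Cc1c(O)cc(O)cc1O | starting material
2 | 1-bromo-3-methylbut-2-ene (prenyl bromide) | CC(C)=CCBr | starting material
3 | 2,4,6-trihydroxy-3-(3-methylbut-2-enyl)benzaldehyde | O=Cc1c(O)c(CC=C(C)C)c(O)cc1O | intermediate
4 | 4,6-bis(allyloxy)-2-hydroxy-3-(3-methylbut-2-enyl)benzaldehyde | O=Cc1c(O)c(CC=C(C)C)c(OCC=C)cc1OCC=C | intermediate
5 | 4,6-bis(allyloxy)-2-methoxy-3-(3-methylbut-2-enyl)benzaldehyde | O=Cc1c(OC)c(CC=C(C)C)c(OCC=C)cc1OCC=C | intermediate
6 | [4,6-bis(allyloxy)-2-methoxy-3-(3-methylbut-2-enyl)phenyl]methanol | OCc1c(OC)c(CC=C(C)C)c(OCC=C)cc1OCC=C | intermediate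
7 | 2,4-dihydroxyphenylacetic acid | OC(=O)Cc1ccc(O)cc1O | starting material
8 | methyl 2-(2,4-dihydroxyphenyl)acetate | COC(=O)Cc1ccc(O)cc1O | intermediate
9 | methyl 2-[2-hydroxy-4-(triisopropylsilyloxy)phenyl]acetate | COC(=O)Cc1ccc(O[Si](C(C)C)(C(C)C)C(C)C)cc1O | intermediate
10 | methyl 2-[2-{[4,6-bis(allyloxy)-2-methoxy-3-(3-methylbut-2-enyl)phenyl]methoxy}-4-(triisopropylsilyloxy)phenyl]acetate | COC(=O)Cc1ccc(O[Si](C(C)C)(C(C)C)C(C)C)cc1OCc1c(OC)c(CC=C(C)C)c(OCC=C)cc1OCC=C | intermediate
11 | methyl 2-diazo-2-[2-{[4,6-bis(allyloxy)-2-methoxy-3-(3-methylbut-2-enyl)phenyl]methoxy}-4-(triisopropylsilyloxy)phenyl]acetate | COC(=O)C(=[N+]=[N-])c1ccc(O[Si](C(C)C)(C(C)C)C(C)C)cc1OCc1c(OC)c(CC=C(C)C)c(OCC=C)cc1OCC=C | intermediate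
12 | methyl (2R,3S)-2-[4,6-bis(allyloxy)-2-methoxy-3-(3-methylbut-2-enyl)phenyl]-6-(triisopropylsilyloxy)-2,3-dihydrobenzofuran-3-carboxylate (cis) | COC(=O)[C@H]1c2ccc(O[Si](C(C)C)(C(C)C)C(C)C)cc2O[C@H]1c1c(OC)c(CC=C(C)C)c(OCC=C)cc1OCC=C | intermediate
13 | {(2R,3R)-2-[4,6-bis(allyloxy)-2-methoxy-3-(3-methylbut-2-enyl)phenyl]-6-(triisopropylsilyloxy)-2,3-dihydrobenzofuran-3-yl}methanol | OC[C@H]1c2ccc(O[Si](C(C)C)(C(C)C)C(C)C)cc2O[C@H]1c1c(OC)c(CC=C(C)C)c(OCC=C)cc1OCC=C | intermediate
14 | 4-[(2R,3R)-3-(hydroxymethyl)-6-(triisopropylsilyloxy)-2,3-dihydrobenzofuran-2-yl]-5-methoxy-6-(3-methylbut-2-enyl)benzene-1,3-diol | OC[C@H]1c2ccc(O[Si](C(C)C)(C(C)C)C(C)C)cc2O[C@H]1c1c(OC)c(CC=C(C)C)c(O)cc1O | intermediate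
15 | (6aR,11aR)-1-methoxy-2-(3-methylbut-2-enyl)-9-(triisopropylsilyloxy)-6a,11a-dihydro-6H-benzofuro[3,2-c]chromen-3-ol | C3[C@H]1c2ccc(O[Si](C(C)C)(C(C)C)C(C)C)cc2O[C@H]1c1c(OC)c(CC=C(C)C)c(O)cc1O3 | intermediate
16 | (6aR,11aR)-1-methoxy-2-(3-methylbut-2-enyl)-3,9-bis(triisopropylsilyloxy)-6a,11a-dihydro-6H-benzofuro[3,2-c]chromen | C3[C@H]1c2ccc(O[Si](C(C)C)(C(C)C)C(C)C)cc2O[C@H]1c1c(OC)c(CC=C(C)C)c(O[Si](C(C)C)(C(C)C)C(C)C)cc1O3 | intermediate
17 | 2-[(3R)-5-methoxy-6-(3-methylbut-2-enyl)-7-(triisopropylsilyloxy)chroman-3-yl]-5-(triisopropylsilyloxy)phenol | COc1c(CC=C(C)C)c(O[Si](C(C)C)(C(C)C)C(C)C)cc2c1C[C@H](c1ccc(O[Si](C(C)C)(C(C)C)C(C)C)cc1O)CO2 | intermediate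
18 | 3-chloro-3-methylbut-1-yne | CC(C)(Cl)C#C | starting material
19 | (3R)-5-methoxy-6-(3-methylbut-2-enyl)-3-[2-(2-methylbut-3-yn-2-yloxy)-4-(triisopropylsilyloxy)phenyl]-7-(triisopropylsilyloxy)chroman | COc1c(CC=C(C)C)c(O[Si](C(C)C)(C(C)C)C(C)C)cc2c1C[C@H](c1ccc(O[Si](C(C)C)(C(C)C)C(C)C)cc1OC(C)(C)C#C)CO2 | intermediate
20 | 2-[(3R)-5-methoxy-6-(3-methylbut-2-enyl)-7-(triisopropylsilyloxy)chroman-3-yl]-6-(3-methylbuta-1,2-dienyl)-5-(triisopropylsilyloxy)phenol (ortho-allenylphenol) | COc1c(CC=C(C)C)c(O[Si](C(C)C)(C(C)C)C(C)C)cc2c1C[C@H](c1ccc(O[Si](C(C)C)(C(C)C)C(C)C)c(C=C=C(C)C)c1O)CO2 | intermediate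
21 | (6Z)-2-[(3R)-5-methoxy-6-(3-methylbut-2-enyl)-7-(triisopropylsilyloxy)chroman-3-yl]-6-(3-methylbut-2-enylidene)-5-(triisopropylsilyloxy)cyclohexa-2,4-dien-1-one (ortho-quinone methide) | COc1c(CC=C(C)C)c(O[Si](C(C)C)(C(C)C)C(C)C)cc2c1C[C@H](C1=CC=C(O[Si](C(C)C)(C(C)C)C(C)C)/C(=C/C=C(C)C)C1=O)CO2 | intermediate
22 | (3R)-3-[2,2-dimethyl-5-(triisopropylsilyloxy)-2H-chromen-8-yl]-5-methoxy-6-(3-methylbut-2-enyl)-7-(triisopropylsilyloxy)chroman | COc1c(CC=C(C)C)c(O[Si](C(C)C)(C(C)C)C(C)C)cc2c1C[C@H](c1ccc(O[Si](C(C)C)(C(C)C)C(C)C)c3c1OC(C)(C)C=C3)CO2 | intermediate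
23 | 8-[(3R)-7-hydroxy-5-methoxy-6-(3-methylbut-2-enyl)chroman-3-yl]-2,2-dimethyl-2H-chromen-5-ol (CNP0119857.1) | COc1c(CC=C(C)C)c(O)cc2c1C[C@H](c1ccc(O)c3c1OC(C)(C)C=C3)CO2 | target

## Step count and least certain steps

Total step count: 17.
Longest linear sequence: 15 steps (steps 1–4 and 7–17, from 1). Steps 5 and 6 form the ring-B branch.

**Step 9 (key step).**
- *What may go wrong.* Ring A is very electron-rich and carries two ortho substituents, so hydride transfer may run ahead of C–C bond formation. The event then becomes stepwise, and both the facial selectivity at C3 and the cis preference erode. Capture of the carbenoid by a terminal allyl alkene of a second molecule is the second leak.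
- *Fallback (from 11, back at 13).* Stereocontrol is moved from the catalyst to a resolution. Diazo ester 11 is decomposed with achiral Rh2(OAc)4 in CH2Cl2 at the same dilution. This should give 12 together with its mirror image, methyl (2S,3R)-2-[4,6-bis(allyloxy)-2-methoxy-3-(3-methylbut-2-enyl)phenyl]-6-(triisopropylsilyloxy)-2,3-dihydrobenzofuran-3-carboxylate F1. Reduction with i-Bu2AlH gives 13 and the enantiomeric (2S,3S) alcohol F2. Esterification of the pair with (S)-2-methoxy-2-phenylacetic acid (DCC, DMAP, CH2Cl2) gives two diastereomers: the (S)-O-methylmandelate of 13 F3 and the (S)-O-methylmandelate of the (2S,3S) alcohol F4. These are separated by chromatography or crystallisation, and i-Bu2AlH at −78 °C releases 13 from F3.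

**Step 14.**
- *What may go wrong.* Loss of H3 from the C4 cation followed by re-reduction would racemise C3. Fluoride-assisted loss of the 7-O-silyl group through a para-quinone-methide pathway would free a second phenol. Adventitious acid could protonate the prenyl alkene.
- *Fallback (from 16, back at 17, no new compound).* The cationic mechanism is replaced by electron transfer. Lithium 4,4'-di-tert-butylbiphenylide in THF at −78 °C adds an electron to the benzylic aryl ether. The radical anion fragments to the ring-B phenoxide and a C4 benzylic radical, which is reduced further and protonated on quenching with NH4Cl. No cation forms next to C3 and no fluoride is present. The isolated alkene, the silyl ethers and the non-benzylic C2–O1 bond should react more slowly.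

**Step 7.**
- *What may go wrong.* The oxyphosphonium salt of the very electron-rich benzylic alcohol may ionise before the phenoxide attacks. This leads to Friedel–Crafts self-condensation and C-benzylation.
- *Fallback (from 5, back at 10).* A storable cationic leaving group replaces the redox condensation. Reductive amination of 5 with dimethylamine and NaBH(OAc)3 gives 1-[4,6-bis(allyloxy)-2-methoxy-3-(3-methylbut-2-enyl)phenyl]-N,N-dimethylmethanamine F5. MeI converts it into [4,6-bis(allyloxy)-2-methoxy-3-(3-methylbut-2-enyl)phenyl]methyl-trimethylammonium iodide F6. The potassium phenoxide of 9 (K2CO3, DMF, 50–60 °C) then displaces trimethylamine from the benzylic carbon to give 10.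

**Step 1.**
- *What may go wrong.* A second C-prenylation, geminal dialkylation with loss of aromaticity, and O-alkylation all drain material.
- *Fallback (from 1, back at 4).* The prenyl group is delivered from oxygen by a sigmatropic shift.
  - Aldehyde 1 is bis-allylated (allyl bromide, K2CO3, DMF) to 4,6-bis(allyloxy)-2-hydroxybenzaldehyde F7.
  - Its remaining phenol is etherified with 18 (CuCl2·2H2O cat., DBU, MeCN) to 4,6-bis(allyloxy)-2-(2-methylbut-3-yn-2-yloxy)benzaldehyde F8.
  - Semihydrogenation (H2, Pd/CaCO3 poisoned with Pb(OAc)2, quinoline) gives 4,6-bis(allyloxy)-2-(2-methylbut-3-en-2-yloxy)benzaldehyde F9.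
  - An aromatic Claisen rearrangement in toluene at 110 °C moves the group to C3, the only free ortho carbon, as a prenyl group and gives 4.
  - Simple allyl aryl ethers need markedly higher temperatures and should stay in place.

**Step 6.**
- *What may go wrong.* Silylation at the 2-oxygen or at both oxygens is possible if the steric bias is insufficient.
- *Fallback (from 7, back at 9).* The 2-oxygen is tied up in a lactone. Acid 7 is dehydrated (p-TsOH cat., toluene, reflux with water removal) to 6-hydroxybenzofuran-2(3H)-one F10. Its only hydroxyl is silylated (TIPSCl, imidazole) to give 6-(triisopropylsilyloxy)benzofuran-2(3H)-one F11. Methanolysis (MeOH, Et3N cat., rt) opens the aryl lactone to 9.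

**Step 15.**
- *What may go wrong.* Etherification of the phenol may be slow because it is crowded by the C3 substituent. Meanwhile 18 can eliminate, and the base can begin to remove a silyl group.
- *Fallback (from 17, back at 22, no new compound).* Ring D is made by a formal [3+3] condensation in place of etherification and rearrangement. Phenol 17 is heated with 3-methylbut-2-enal, PhB(OH)2 and AcOH in toluene with removal of water. A cyclic aryl boronate delivers the aldehyde to the ortho carbon C3', and collapse to the ortho-quinone methide 21 followed by electrocyclisation gives 22 directly.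

## Further compounds

F1 | step 9 | methyl (2S,3R)-2-[4,6-bis(allyloxy)-2-methoxy-3-(3-methylbut-2-enyl)phenyl]-6-(triisopropylsilyloxy)-2,3-dihydrobenzofuran-3-carboxylate | COC(=O)[C@@H]1c2ccc(O[Si](C(C)C)(C(C)C)C(C)C)cc2O[C@@H]1c1c(OC)c(CC=C(C)C)c(OCC=C)cc1OCC=C
F2 | step 9 | {(2S,3S)-2-[4,6-bis(allyloxy)-2-methoxy-3-(3-methylbut-2-enyl)phenyl]-6-(triisopropylsilyloxy)-2,3-dihydrobenzofuran-3-yl}methanol | OC[C@@H]1c2ccc(O[Si](C(C)C)(C(C)C)C(C)C)cc2O[C@@H]1c1c(OC)c(CC=C(C)C)c(OCC=C)cc1OCC=C
F3 | step 9 | (S)-O-methylmandelate of 13 | CO[C@H](C(=O)OC[C@H]1c2ccc(O[Si](C(C)C)(C(C)C)C(C)C)cc2O[C@H]1c1c(OC)c(CC=C(C)C)c(OCC=C)cc1OCC=C)c1ccccc1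
F4 | step 9 | (S)-O-methylmandelate of the (2S,3S) alcohol | CO[C@H](C(=O)OC[C@@H]1c2ccc(O[Si](C(C)C)(C(C)C)C(C)C)cc2O[C@@H]1c1c(OC)c(CC=C(C)C)c(OCC=C)cc1OCC=C)c1ccccc1
F0 | step 14 | none | none
F5 | step 7 | 1-[4,6-bis(allyloxy)-2-methoxy-3-(3-methylbut-2-enyl)phenyl]-N,N-dimethylmethanamine | CN(C)Cc1c(OC)c(CC=C(C)C)c(OCC=C)cc1OCC=C
F6 | step 7 | [4,6-bis(allyloxy)-2-methoxy-3-(3-methylbut-2-enyl)phenyl]methyl-trimethylammonium iodide | C[N+](C)(C)Cc1c(OC)c(CC=C(C)C)c(OCC=C)cc1OCC=C.[I-]
F7 | step 1 | 4,6-bis(allyloxy)-2-hydroxybenzaldehyde | O=Cc1c(O)cc(OCC=C)cc1OCC=C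
F8 | step 1 | 4,6-bis(allyloxy)-2-(2-methylbut-3-yn-2-yloxy)benzaldehyde | O=Cc1c(OC(C)(C)C#C)cc(OCC=C)cc1OCC=C
F9 | step 1 | 4,6-bis(allyloxy)-2-(2-methylbut-3-en-2-yloxy)benzaldehyde | O=Cc1c(OC(C)(C)C=C)cc(OCC=C)cc1OCC=C
F10 | step 6 | 6-hydroxybenzofuran-2(3H)-one | O=C1Cc2ccc(O)cc2O1
F11 | step 6 | 6-(triisopropylsilyloxy)benzofuran-2(3H)-one | O=C1Cc2ccc(O[Si](C(C)C)(C(C)C)C(C)C)cc2O1
F0 | step 15 | none | none
A1 | alternative 1 | phloroglucinol (benzene-1,3,5-triol) | Oc1cc(O)cc(O)c1
A2 | alternative 1 | 2-[2,2-dimethyl-5-(triisopropylsilyloxy)-2H-chromen-8-yl]prop-2-enal | O=CC(=C)c1ccc(O[Si](C(C)C)(C(C)C)C(C)C)c2c1OC(C)(C)C=C2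
A3 | alternative 1 | (3R)-3-[2,2-dimethyl-5-(triisopropylsilyloxy)-2H-chromen-8-yl]chroman-2,5,7-triol (lactol, C2 epimers) | Oc1cc(O)cc2c1C[C@H](c1ccc(O[Si](C(C)C)(C(C)C)C(C)C)c3c1OC(C)(C)C=C3)C(O)O2
A4 | alternative 2 | (3R)-7-acetoxy-3-[4-acetoxy-2-hydroxy-3-(3-methylbut-2-enyl)phenyl]-5-methoxy-6-(3-methylbut-2-enyl)chroman | COc1c(CC=C(C)C)c(OC(C)=O)cc2c1C[C@H](c1ccc(OC(C)=O)c(CC=C(C)C)c1O)CO2
A5 | alternative 2 | 7,4'-di-O-acetate of 23 | COc1c(CC=C(C)C)c(OC(C)=O)cc2c1C[C@H](c1ccc(OC(C)=O)c3c1OC(C)(C)C=C3)CO2
A6 | alternative 3 | 2-{[6-bromo-2-methoxy-3-(3-methylbut-2-enyl)-4-(triisopropylsilyloxy)phenyl]methyl}-2-[2,2-dimethyl-5-(triisopropylsilyloxy)-2H-chromen-8-yl]propane-1,3-diol | COc1c(CC=C(C)C)c(O[Si](C(C)C)(C(C)C)C(C)C)cc(Br)c1CC(CO)(CO)c1ccc(O[Si](C(C)C)(C(C)C)C(C)C)c2c1OC(C)(C)C=C2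
A7 | alternative 3 | {(3R)-3-[2,2-dimethyl-5-(triisopropylsilyloxy)-2H-chromen-8-yl]-5-methoxy-6-(3-methylbut-2-enyl)-7-(triisopropylsilyloxy)chroman-3-yl}methanol | COc1c(CC=C(C)C)c(O[Si](C(C)C)(C(C)C)C(C)C)cc2c1C[C@](CO)(c1ccc(O[Si](C(C)C)(C(C)C)C(C)C)c3c1OC(C)(C)C=C3)CO2
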